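## The problem

Target 24 is a linear pentamer of oxygenated benzene rings held together only by four diaryl ether oxygens. Rings are lettered A to E from the 3,5-dihydroxyphenoxy end, the ether oxygens O1 to O4 in the same order, and C1 of each ring is the carbon bonded to the ether oxygen nearer ring A. Ring A is joined through one carbon, rings B and D through the adjacent carbons C1 and C6, ring C through C1 and C4, and ring E through C1. There is no stereocentre and no other element of chirality, so nothing has to be set and nothing can direct anything else; the difficulty is purely one of constitution. Every ether oxygen is bonded to a C1 carbon (of ring B, C, D or E) that has oxygen substituents on both neighbours, and all five rings are electron-rich. Unassisted SNAr is therefore impossible, and copper-mediated coupling of such hindered partners is unreliable. Eleven hydroxyls of similar reactivity mean that the choice of which oxygen becomes a bridge and which stays a phenol must be built into the monomers. The free polyphenol is prone to air oxidation, above all in base, so it should be released last and under acidic, non-oxidising conditions. The enabling feature is that rings B, D and E carry a hydroxyl on C4, para to C1, and ring C carries O3 on C4, again para to C1. An acyl group on C4 can therefore activate a C1 fluoride towards a phenoxide and later be converted into the C4–O bond by migration of the ring from carbon to oxygen.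

## Retrosynthesis

**24 to 22.** The eleven hydroxyls are traced back to eight methyl ethers and three acetates. Cleaving the eight O–CH3 bonds of triol 23 with a boron halide is the only step that exposes the sensitive polyphenol, and it does so in acid. Triol 23 comes from tris(acetate) 22 by methanolysis. Methyl ethers are preferred to benzyl ethers because they survive carbonate at 120 °C, peracid and palladium, and because the syringyl and guaiacyl starting materials already carry them.

**22 to 21 (key disconnection).** The three C4–O bonds of rings B, D and E are cut, leading back to tris(methyl ketone) 21, in which each of these oxygens is replaced by an acetyl carbon. The neighbouring option, carrying these oxygens as ethers from the start, would leave C1 of each ring unactivated and would force four hindered copper couplings. The acetyl group makes C1 electrophilic, is inert as a nucleophile during chain growth, and is converted to oxygen in one operation at the end. The forward step must oxidise three ketones in the presence of five electron-rich rings, with the aryl group migrating each time.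

**21 to 17 and 20.** The O4–C1 bond of ring E is cut. Ring E becomes fluoride 20, activated by its para acetyl group, and the rest becomes tetramer phenol 17. This is the most hindered union (a phenoxide next to an aryloxy group attacks a carbon between two methoxy groups), so it is placed where the electrophile is a cheap monomer that can be used in excess.

**17 to 14 and 4.** The C6 hydroxyl of ring D is traced to a bromine (bromide 15), and the O3–C1 bond of ring D is then cut to give trimer phenol 14 and bromofluoride 4. Bromine is chosen over an alkoxy group on C6 for three reasons. It enters acetovanillone at a single possible position. It adds inductive activation to the C1 fluoride. And it avoids a regioselective mono-protection of a catechol. The price is one borylation–oxidation per ring.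

**14 to 8 and 11.** The C4 hydroxyl of ring C is traced to a formyl group (aldehyde 12), and the O2–C1 bond of ring C is cut to give dimer phenol 8 and fluoroaldehyde 11. Ring C needs a formyl and not an acetyl group because its C4 oxygen must be unmasked midway, while the ring B ketone stays untouched. The forward oxidation therefore has to distinguish an aldehyde from a methyl ketone. This also fixes the direction of growth from A to E, since ring C must be an electrophile before it can be a nucleophile.

**8 to 4 and 5.** The C6 hydroxyl of ring B is again traced to bromine (bromide 6), and the O1–C1 bond of ring B is cut to give 3,5-dimethoxyphenol 5 and the same bromofluoride 4 that serves for ring D.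

**Monomers.** Fluorides 4, 11 and 20 are traced to phenols 2, 9 and 18 by deoxyfluorination through the aryl fluorosulfonates 3, 10 and 19. Bromophenol 2 comes from acetovanillone 1 by ring bromination. Syringaldehyde 9 and acetosyringone 18 are commercial. Every oxygen of the target is thus in place in a commercial phenol, except the three introduced from the acetyl groups, the one from the formyl group and the two from the bromides.

## Roads not taken

**Alternative 1:** Ring B is cut at its C2–O(methyl) and C6–O2 bonds, back to 2,6-dichloro-1,4-benzoquinone A2 and the ring C phenol A3. In the forward direction, methoxide and then the phenoxide of A3 each replace one chloride by addition–elimination, giving quinone ether A1. This is milder than anything in the chosen plan: the substitution runs at or below room temperature, needs no fluoride and no activating group, and delivers ring B with oxygen already on C1 and C4. On these points it is better. Its weak points for this target are three. Two different nucleophiles on a symmetric dichloride invite statistical mixtures, and the quinone is an oxidant towards electron-rich phenoxides. After reduction of A1, O1 must be formed at the C1 oxygen, which is flanked on both sides, in the presence of the unhindered C4 oxygen and with an unactivated ring A partner, so a protection step and a hindered copper coupling return. And only one ring is addressed; ring D would need the same sequence with a trimer as the phenoxide. The chosen plan sets against the mildness of A1 an activation that applies equally to all four ether bonds and regiochemistry fixed by the monomers.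

**Alternative 2:** Ring D is cut at C2–C3 and C4–C5, back to cyclobutenone A5 and ethoxyacetylene A6. On heating, A5 opens to a vinylketene, adds A6 and recloses by 6π electrocyclisation to pentamer A4, with ring D formed as a phenol. This is convergent, it fixes the substitution pattern of ring D by the mechanism, and it avoids exposing a finished electron-rich pentamer to peracid. In this last respect it is better than the chosen plan. The cost lies in A5. It must carry the ring E aryloxy group on the alkene and the whole A–B–C aryloxy group on the sp3 carbon next to the carbonyl, where it is a ready leaving group. Both C–O bonds (O3 and O4) would have to be made on a strained four-membered ring, for which there is little analogy. The free C2 hydroxyl and the ethyl ether that distinguish ring D in A4 have no use, since all oxygens are unmasked together. The chosen plan is linear and longer from the first monomer, but each of its bond formations has a close analogue.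

**Alternative 3:** Ring A is cut at C3–C4, back to the 4-aryloxy-6-methyl-2-pyranone A8. A strong lithium amide base deprotonates the C6 methyl group; ring opening and C-acylation at the former lactone carbonyl give the A–B dimer A7 with both ring A hydroxyls free. The O1 bond is made at the pyranone stage by vinylogous acyl substitution, which is easier than SNAr on a flanked fluoride, and two fewer methyl ethers need cleaving at the end. Both are real advantages. But the plan spends its key step on the one ring that is unhindered and can be bought as 3,5-dimethoxyphenol 5. The free resorcinol hydroxyls of A7 would have to be protected again before chain growth. And the benzyl-masked oxygen of ring B then has to be joined to ring C with no activating group on either side. The chosen plan gives up the easy O1 bond formation of A8 (its own step 3 is already the least demanding SNAr) in exchange for a solution to the three hard ether bonds.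

Key step: step 12

## Route

Remark on the chemistry: 24 has no stereogenic element, so no SMILES carries a stereodescriptor. Compounds 1, 5, 9 and 18 are taken as commercial, and SO2F2 is taken from a cylinder or generated ex situ.

Step 1
Reactants: 1 acetovanillone
Product: 2 1-(3-bromo-4-hydroxy-5-methoxyphenyl)ethanone
Conditions: Br2 (1.05 equiv), NaOAc, AcOH, 20 °C
Reagents that add atoms: bromine, BrBr
Why: Electrophilic aromatic bromination directed by the free hydroxyl; C5 is the only open position ortho to it (the para position carries the acetyl group), so a single regioisomer is expected, and the acetate buffer suppresses acid-catalysed side-chain bromination.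

Step 2
Reactants: 2 1-(3-bromo-4-hydroxy-5-methoxyphenyl)ethanone
Product: 4 1-(3-bromo-4-fluoro-5-methoxyphenyl)ethanone, via aryl fluorosulfonate 3 (not isolated)
Conditions: SO2F2 (1 atm), NMe4F (anhydrous, 3 equiv), DMF, 25 °C then 80 °C
Reagents that add atoms: tetramethylammonium fluoride, C[N+](C)(C)C.[F-] (the fluorine of 4); sulfuryl fluoride, O=S(=O)(F)F (the SO2F group of 3 only)
Why: Deoxyfluorination of a phenol through its aryl fluorosulfonate: the phenoxide is sulfonylated by the small electrophile SO2F2, and fluoride then displaces fluorosulfate at the ipso carbon in an SNAr-type substitution that the para acetyl and ortho bromine accelerate.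

Step 3
Reactants: 4 1-(3-bromo-4-fluoro-5-methoxyphenyl)ethanone; 5 3,5-dimethoxyphenol
Product: 6 1-[3-bromo-4-(3,5-dimethoxyphenoxy)-5-methoxyphenyl]ethanone
Conditions: K2CO3, DMSO, 80 °C
Reagents that add atoms: none
Why: SNAr of an unhindered phenoxide on a fluoride activated by a para acetyl group and an ortho bromine (forms O1–C1 of ring B); the bromide is meta to the acetyl group and is not displaced in the absence of a transition metal.

Step 4
Reactants: 6 1-[3-bromo-4-(3,5-dimethoxyphenoxy)-5-methoxyphenyl]ethanone
Product: 8 1-[4-(3,5-dimethoxyphenoxy)-3-hydroxy-5-methoxyphenyl]ethanone, via pinacol boronate 7 (not isolated)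
Conditions: B2pin2, Pd(dppf)Cl2 (5 mol %), KOAc, 1,4-dioxane, 90 °C; then H2O2 (30% aq), NaOH (1 M aq), THF, 0 °C
Reagents that add atoms: hydrogen peroxide, OO (the hydroxyl oxygen of 8); bis(pinacolato)diboron, CC1(C)OB(OC1(C)C)B1OC(C)(C)C(C)(C)O1 (the boryl group of 7 only)
Why: Miyaura borylation of the aryl bromide followed by oxidation of the C–B bond, in which the aryl group shifts from boron to the hydroperoxide oxygen at the same carbon; the cold, brief oxidation leaves the ketone and the diaryl ether alone.

Step 5
Reactants: 9 syringaldehyde
Product: 11 4-fluoro-3,5-dimethoxybenzaldehyde, via aryl fluorosulfonate 10 (not isolated)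
Conditions: SO2F2 (1 atm), NMe4F (anhydrous, 3 equiv), DMF, 25 °C then 60 °C
Reagents that add atoms: tetramethylammonium fluoride, C[N+](C)(C)C.[F-] (the fluorine of 11); sulfuryl fluoride, O=S(=O)(F)F (the SO2F group of 10 only)
Why: Same deoxyfluorination through the aryl fluorosulfonate; the para formyl group is the strongest activator of the three phenols used and has no enolisable hydrogen.

Step 6
Reactants: 8 1-[4-(3,5-dimethoxyphenoxy)-3-hydroxy-5-methoxyphenyl]ethanone; 11 4-fluoro-3,5-dimethoxybenzaldehyde
Product: 12 4-[5-acetyl-2-(3,5-dimethoxyphenoxy)-3-methoxyphenoxy]-3,5-dimethoxybenzaldehyde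
Conditions: K2CO3, DMSO, 90 °C
Reagents that add atoms: none
Why: SNAr of the ring B phenoxide on the formyl-activated fluoride (forms O2–C1 of ring C); carbonate in an aprotic solvent deprotonates the phenol but not the methyl ketone to any useful extent, as in the known unions of hydroxyacetophenones with fluorobenzaldehydes, so aldol condensation should not compete.

Step 7
Reactants: 12 4-[5-acetyl-2-(3,5-dimethoxyphenoxy)-3-methoxyphenoxy]-3,5-dimethoxybenzaldehyde
Product: 14 1-[4-(3,5-dimethoxyphenoxy)-3-(4-hydroxy-2,6-dimethoxyphenoxy)-5-methoxyphenyl]ethanone, via aryl formate 13 (not isolated)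
Conditions: mCPBA (1.2 equiv), CH2Cl2, 0 °C; then K2CO3 (cat.), MeOH, 20 °C
Reagents that add atoms: 3-chloroperoxybenzoic acid, OOC(=O)c1cccc(Cl)c1
Why: Baeyer–Villiger (Dakin-type) oxidation of an aryl aldehyde, which reacts with peracid far faster than the ring B methyl ketone; the ring, para to O2, migrates in preference to hydride, and catalytic carbonate in methanol then transesterifies the formate without touching the ketone.

Step 8
Reactants: 14 1-[4-(3,5-dimethoxyphenoxy)-3-(4-hydroxy-2,6-dimethoxyphenoxy)-5-methoxyphenyl]ethanone; 4 1-(3-bromo-4-fluoro-5-methoxyphenyl)ethanone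
Product: 15 tetramer bromide (rings A to D; acetyl on C4 of rings B and D, bromine on C6 of ring D, six methyl ethers)
Conditions: Cs2CO3, DMSO, 100 °C
Reagents that add atoms: none
Why: SNAr of the ring C phenoxide, which has hydrogen on both neighbours, on bromofluoride 4 (forms O3–C1 of ring D); fluoride on an acetyl-activated carbon is displaced much faster than the aryloxy groups of the existing activated ethers.

Step 9
Reactants: 15 tetramer bromide
Product: 17 tetramer phenol (rings A to D; hydroxyl on C6 of ring D), via pinacol boronate 16 (not isolated)
Conditions: B2pin2, Pd(dppf)Cl2 (5 mol %), KOAc, 1,4-dioxane, 90 °C; then H2O2 (30% aq), NaOH (1 M aq), THF, 0 °C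
Reagents that add atoms: hydrogen peroxide, OO (the hydroxyl oxygen of 17); bis(pinacolato)diboron, CC1(C)OB(OC1(C)C)B1OC(C)(C)C(C)(C)O1 (the boryl group of 16 only)
Why: Miyaura borylation and boronate oxidation as in step 4; the two ketones and the electron-rich rings are spectators under both sets of conditions.

Step 10
Reactants: 18 acetosyringone
Product: 20 1-(4-fluoro-3,5-dimethoxyphenyl)ethanone, via aryl fluorosulfonate 19 (not isolated)
Conditions: SO2F2 (1 atm), NMe4F (anhydrous, 3 equiv), DMF, 25 °C then 80 °C
Reagents that add atoms: tetramethylammonium fluoride, C[N+](C)(C)C.[F-] (the fluorine of 20); sulfuryl fluoride, O=S(=O)(F)F (the SO2F group of 19 only)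
Why: Deoxyfluorination through the aryl fluorosulfonate as in steps 2 and 5; the para acetyl group stabilises the negative charge that builds up in the ring as fluoride attacks the ipso carbon.

Step 11
Reactants: 17 tetramer phenol; 20 1-(4-fluoro-3,5-dimethoxyphenyl)ethanone
Product: 21 pentamer tris(methyl ketone) (acetyl on C4 of rings B, D and E; eight methyl ethers)
Conditions: Cs2CO3, DMSO, 120 °C, 20 in excess (2 equiv)
Reagents that add atoms: none
Why: SNAr of the ring D phenoxide on the acetyl-activated fluoride (forms O4–C1 of ring E); cesium phenoxide in DMSO is poorly ion-paired and the monomeric electrophile is used in excess to offset the hindrance on both sides.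

Step 12
Reactants: 21 pentamer tris(methyl ketone)
Product: 22 pentamer tris(acetate) (acetoxy on C4 of rings B, D and E; eight methyl ethers)
Conditions: mCPBA (9 equiv), NaHCO3, CH2Cl2, 0 °C to 40 °C
Reagents that add atoms: 3-chloroperoxybenzoic acid, OOC(=O)c1cccc(Cl)c1 (one oxygen per ketone)
Why: Threefold Baeyer–Villiger oxidation of aryl methyl ketones. The peracid adds to each acetyl carbonyl to give a tetrahedral peroxy adduct, and the ring then shifts from carbon to the nearer peroxide oxygen as 3-chlorobenzoate leaves; this forms the C4–O bond of rings B, D and E in three independent events. No ring is closed and no stereocentre is created. The closest known reaction is the peracid oxidation of 3,4,5-trialkoxyacetophenones to the corresponding aryl acetates. The selectivity required is aryl over methyl migration, and it is secured by the ether oxygen on C1 para to each migrating carbon, which stabilises the electron-deficient migrating ring, whereas the methyl group has no such support. The second requirement is that ketone oxidation outruns electrophilic attack of the peracid on the electron-rich rings A and C; NaHCO3 removes the acid that would catalyse ring hydroxylation. The aryl acetates are stable to the buffered medium, so 22 is isolated as such.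

Step 13
Reactants: 22 pentamer tris(acetate)
Product: 23 pentamer triol (hydroxyl on C4 of rings B, D and E; eight methyl ethers)
Conditions: K2CO3 (cat.), MeOH, 0 °C to 20 °C, argon; AcOH quench
Reagents that add atoms: none
Why: Base-catalysed transesterification of aryl acetates, which are far more labile than any other group present; exclusion of air protects the electron-rich phenoxides.

Step 14
Reactants: 23 pentamer triol
Product: 24 CNP0018313.0
Conditions: BBr3 (30 equiv), CH2Cl2, −78 °C to 20 °C; then MeOH and H2O, 0 °C
Reagents that add atoms: none
Why: Lewis acid demethylation of aryl methyl ethers: boron coordinates each methoxy oxygen and bromide attacks the methyl carbon; diaryl ether C–O bonds offer no sp3 carbon for this attack and persist, and the polyphenol is liberated only on acidic hydrolysis of the aryl borates.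

## Compound list

1 | acetovanillone, 1-(4-hydroxy-3-methoxyphenyl)ethanone | CC(=O)c1ccc(O)c(OC)c1 | starting material
2 | 1-(3-bromo-4-hydroxy-5-methoxyphenyl)ethanone | CC(=O)c1cc(Br)c(O)c(OC)c1 | intermediate
3 | 4-acetyl-2-bromo-6-methoxyphenyl fluorosulfonate | CC(=O)c1cc(Br)c(OS(=O)(=O)F)c(OC)c1 | intermediate
4 | 1-(3-bromo-4-fluoro-5-methoxyphenyl)ethanone | CC(=O)c1cc(Br)c(F)c(OC)c1 | intermediate
5 | 3,5-dimethoxyphenol | COc1cc(O)cc(OC)c1 | starting material
6 | 1-[3-bromo-4-(3,5-dimethoxyphenoxy)-5-methoxyphenyl]ethanone | COc1cc(OC)cc(Oc2c(OC)cc(C(C)=O)cc2Br)c1 | intermediate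
7 | 1-[4-(3,5-dimethoxyphenoxy)-3-methoxy-5-(4,4,5,5-tetramethyl-1,3,2-dioxaborolan-2-yl)phenyl]ethanone | COc1cc(OC)cc(Oc2c(OC)cc(C(C)=O)cc2B2OC(C)(C)C(C)(C)O2)c1 | intermediate
8 | 1-[4-(3,5-dimethoxyphenoxy)-3-hydroxy-5-methoxyphenyl]ethanone | COc1cc(OC)cc(Oc2c(OC)cc(C(C)=O)cc2O)c1 | intermediate
9 | syringaldehyde, 4-hydroxy-3,5-dimethoxybenzaldehyde | COc1cc(C=O)cc(OC)c1O | starting material
10 | 4-formyl-2,6-dimethoxyphenyl fluorosulfonate | COc1cc(C=O)cc(OC)c1OS(=O)(=O)F | intermediate
11 | 4-fluoro-3,5-dimethoxybenzaldehyde | COc1cc(C=O)cc(OC)c1F | intermediate
12 | 4-[5-acetyl-2-(3,5-dimethoxyphenoxy)-3-methoxyphenoxy]-3,5-dimethoxybenzaldehyde | COc1cc(OC)cc(Oc2c(OC)cc(C(C)=O)cc2Oc2c(OC)cc(C=O)cc2OC)c1 | intermediate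
13 | 4-[5-acetyl-2-(3,5-dimethoxyphenoxy)-3-methoxyphenoxy]-3,5-dimethoxyphenyl formate | COc1cc(OC)cc(Oc2c(OC)cc(C(C)=O)cc2Oc2c(OC)cc(OC=O)cc2OC)c1 | intermediate
14 | 1-[4-(3,5-dimethoxyphenoxy)-3-(4-hydroxy-2,6-dimethoxyphenoxy)-5-methoxyphenyl]ethanone | COc1cc(OC)cc(Oc2c(OC)cc(C(C)=O)cc2Oc2c(OC)cc(O)cc2OC)c1 | intermediate
15 | tetramer bromide, 1-[3-bromo-4-{4-[5-acetyl-2-(3,5-dimethoxyphenoxy)-3-methoxyphenoxy]-3,5-dimethoxyphenoxy}-5-methoxyphenyl]ethanone | COc1cc(OC)cc(Oc2c(OC)cc(C(C)=O)cc2Oc2c(OC)cc(Oc3c(OC)cc(C(C)=O)cc3Br)cc2OC)c1 | intermediate
16 | tetramer pinacol boronate, as 15 with 4,4,5,5-tetramethyl-1,3,2-dioxaborolan-2-yl in place of bromine | COc1cc(OC)cc(Oc2c(OC)cc(C(C)=O)cc2Oc2c(OC)cc(Oc3c(OC)cc(C(C)=O)cc3B3OC(C)(C)C(C)(C)O3)cc2OC)c1 | intermediate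
17 | tetramer phenol, 1-[4-{4-[5-acetyl-2-(3,5-dimethoxyphenoxy)-3-methoxyphenoxy]-3,5-dimethoxyphenoxy}-3-hydroxy-5-methoxyphenyl]ethanone | COc1cc(OC)cc(Oc2c(OC)cc(C(C)=O)cc2Oc2c(OC)cc(Oc3c(OC)cc(C(C)=O)cc3O)cc2OC)c1 | intermediate
18 | acetosyringone, 1-(4-hydroxy-3,5-dimethoxyphenyl)ethanone | CC(=O)c1cc(OC)c(O)c(OC)c1 | starting material
19 | 4-acetyl-2,6-dimethoxyphenyl fluorosulfonate | CC(=O)c1cc(OC)c(OS(=O)(=O)F)c(OC)c1 | intermediate
20 | 1-(4-fluoro-3,5-dimethoxyphenyl)ethanone | CC(=O)c1cc(OC)c(F)c(OC)c1 | intermediate
21 | pentamer tris(methyl ketone), acetyl on C4 of rings B, D and E, eight methyl ethers | COc1cc(OC)cc(Oc2c(OC)cc(C(C)=O)cc2Oc2c(OC)cc(Oc3c(OC)cc(C(C)=O)cc3Oc3c(OC)cc(C(C)=O)cc3OC)cc2OC)c1 | intermediate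
22 | pentamer tris(acetate), acetoxy on C4 of rings B, D and E, eight methyl ethers | COc1cc(OC)cc(Oc2c(OC)cc(OC(C)=O)cc2Oc2c(OC)cc(Oc3c(OC)cc(OC(C)=O)cc3Oc3c(OC)cc(OC(C)=O)cc3OC)cc2OC)c1 | intermediate
23 | pentamer triol, hydroxyl on C4 of rings B, D and E, eight methyl ethers | COc1cc(OC)cc(Oc2c(OC)cc(O)cc2Oc2c(OC)cc(Oc3c(OC)cc(O)cc3Oc3c(OC)cc(O)cc3OC)cc2OC)c1 | intermediate
24 | CNP0018313.0, the free undecahydroxy pentamer | Oc1cc(O)cc(Oc2c(O)cc(O)cc2Oc2c(O)cc(Oc3c(O)cc(O)cc3Oc3c(O)cc(O)cc3O)cc2O)c1 | target

## Step count and least certain steps

Total: 14 steps. Longest linear sequence: 12 steps (steps 1 to 4, 6 to 9 and 11 to 14, from 1).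

**Step 12 (key step).** The most likely failure is incomplete threefold oxidation, because buffered peracid reacts slowly with aryl ketones. Long exposure in turn allows electrophilic hydroxylation and over-oxidation of rings A and C. The fallback changes the oxidation level first. From 21, NaBH4 in MeOH/THF should reduce the three ketones to the pentamer tris(1-hydroxyethyl) compound F1, a stereoisomer mixture whose carbinol centres are destroyed in the next operation. H2O2 with BF3·OEt2 in CH2Cl2 at 0 °C should then give the benzylic hydroperoxides, which undergo Hock rearrangement (aryl shift to oxygen, loss of acetaldehyde). This returns to the route at triol 23 and skips 22.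

**Step 11.** Both partners are hindered and the fluoride is activated only by an acetyl group, so the substitution may be slow enough for base-induced aldol self-condensation of the methyl ketones and aryloxy exchange at the activated ethers to take over. The fallback forms O4 from the other side. From bromide 15, an Ullmann-type coupling with acetosyringone 18 (CuI, picolinic acid, K3PO4, DMSO, 100 °C) should give 21 directly. It bypasses steps 9 and 10 and makes no new compound (F0).

**Step 7.** Chemoselectivity may be lost in two ways: the ring B ketone may also be oxidised, which after methanolysis gives a second nucleophilic phenol, or hydride may migrate in place of the ring, giving the carboxylic acid. The fallback removes the ketone from play. From 8, ethylene glycol with TsOH in toluene under water removal should give the ketal phenol F2. SNAr with 11 (K2CO3, DMSO, 90 °C) then gives the ketal aldehyde F3. Buffered mCPBA gives the ketal formate F4, and catalytic K2CO3 in MeOH gives the ketal trimer phenol F5. Aqueous HCl in THF returns 14. The same detour also takes the enolisable ketone out of step 6.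

**Step 10.** Fluoride may attack sulfur instead of the ring carbon, returning the phenoxide and stalling the reaction at a carbon flanked by two methoxy groups. The basic fluoride may also enolise the ketone and start aldol condensation. Steps 2 and 5 use the same reaction on rings that are more strongly activated (by bromine and by formyl respectively). The fallback forms the C–F bond on a metal. From 18, Tf2O and pyridine should give the aryl triflate F6. Palladium-catalysed fluorination ([(cinnamyl)PdCl]2, tBuBrettPhos, CsF, toluene, 110 °C), by reductive elimination from an arylpalladium fluoride of divalent palladium, then returns to the route at 20. The absence of ortho hydrogens excludes regioisomeric fluorides.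

**Step 14.** Cleavage of eight methyl ethers may stop short and give partially methylated mixtures, and the free polyphenol may be lost to air oxidation and to irreversible adsorption during isolation. The fallback changes how the product is isolated. From 23, after the BBr3 treatment and methanol quench, the crude material is acetylated (Ac2O, pyridine) to the undecaacetate F7. This is stable and can be purified on silica; under-demethylated material separates at this stage and can be resubmitted. Catalytic NaOMe in MeOH under argon, followed by an acidic resin, then returns to the route at 24.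

## Further compounds

F1 | step 12 | pentamer tris(1-hydroxyethyl) compound, 1-hydroxyethyl on C4 of rings B, D and E, eight methyl ethers, stereoisomer mixture | COc1cc(OC)cc(Oc2c(OC)cc(C(C)O)cc2Oc2c(OC)cc(Oc3c(OC)cc(C(C)O)cc3Oc3c(OC)cc(C(C)O)cc3OC)cc2OC)c1
F0 | step 11 | none | none
F2 | step 7 | 2-(3,5-dimethoxyphenoxy)-3-methoxy-5-(2-methyl-1,3-dioxolan-2-yl)phenol | COc1cc(OC)cc(Oc2c(OC)cc(C3(C)OCCO3)cc2O)c1
F3 | step 7 | 4-[2-(3,5-dimethoxyphenoxy)-3-methoxy-5-(2-methyl-1,3-dioxolan-2-yl)phenoxy]-3,5-dimethoxybenzaldehyde | COc1cc(OC)cc(Oc2c(OC)cc(C3(C)OCCO3)cc2Oc2c(OC)cc(C=O)cc2OC)c1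
F4 | step 7 | 4-[2-(3,5-dimethoxyphenoxy)-3-methoxy-5-(2-methyl-1,3-dioxolan-2-yl)phenoxy]-3,5-dimethoxyphenyl formate | COc1cc(OC)cc(Oc2c(OC)cc(C3(C)OCCO3)cc2Oc2c(OC)cc(OC=O)cc2OC)c1
F5 | step 7 | 4-[2-(3,5-dimethoxyphenoxy)-3-methoxy-5-(2-methyl-1,3-dioxolan-2-yl)phenoxy]-3,5-dimethoxyphenol | COc1cc(OC)cc(Oc2c(OC)cc(C3(C)OCCO3)cc2Oc2c(OC)cc(O)cc2OC)c1
F6 | step 10 | 4-acetyl-2,6-dimethoxyphenyl trifluoromethanesulfonate | CC(=O)c1cc(OC)c(OS(=O)(=O)C(F)(F)F)c(OC)c1
F7 | step 14 | undecaacetate of 24 | CC(=O)Oc1cc(OC(C)=O)cc(Oc2c(OC(C)=O)cc(OC(C)=O)cc2Oc2c(OC(C)=O)cc(Oc3c(OC(C)=O)cc(OC(C)=O)cc3Oc3c(OC(C)=O)cc(OC(C)=O)cc3OC(C)=O)cc2OC(C)=O)c1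
A1 | alternative 1 | 2-[4-(benzyloxy)-2,6-dimethoxyphenoxy]-6-methoxy-1,4-benzoquinone | COC1=CC(=O)C=C(Oc2c(OC)cc(OCc3ccccc3)cc2OC)C1=O
A2 | alternative 1 | 2,6-dichloro-1,4-benzoquinone | ClC1=CC(=O)C=C(Cl)C1=O
A3 | alternative 1 | 4-(benzyloxy)-2,6-dimethoxyphenol | COc1cc(OCc2ccccc2)cc(OC)c1O
A4 | alternative 2 | pentamer with free C2 hydroxyl and C4 ethoxy on ring D, all other oxygens methylated | COc1cc(OC)cc(Oc2c(OC)cc(OC)cc2Oc2c(OC)cc(Oc3c(O)cc(OCC)cc3Oc3c(OC)cc(OC)cc3OC)cc2OC)c1
A5 | alternative 2 | 4-{4-[2-(3,5-dimethoxyphenoxy)-3,5-dimethoxyphenoxy]-3,5-dimethoxyphenoxy}-3-(2,4,6-trimethoxyphenoxy)cyclobut-2-en-1-one, racemic | O=C1C=C(Oc2c(OC)cc(OC)cc2OC)C1Oc1cc(OC)c(Oc2cc(OC)cc(OC)c2Oc2cc(OC)cc(OC)c2)c(OC)c1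
A6 | alternative 2 | ethoxyacetylene | CCOC#C
A7 | alternative 3 | 5-[2-(benzyloxy)-4,6-dimethoxyphenoxy]benzene-1,3-diol | Oc1cc(O)cc(Oc2c(OC)cc(OC)cc2OCc2ccccc2)c1
A8 | alternative 3 | 4-[2-(benzyloxy)-4,6-dimethoxyphenoxy]-6-methyl-2H-pyran-2-one | Cc1cc(Oc2c(OC)cc(OC)cc2OCc2ccccc2)cc(=O)o1
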